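A direct plan would condense 2′-hydroxy-3′,4′,5′,6′-tetramethoxyacetophenone A1 with isovanillin A2 to chalcone A3, close A3 to racemic flavanone A4, oxygenate ring B of A4 at C2′ while dehydrogenating C2–C3 to give flavone A5, and finally cleave the 5-O-methyl ether of A5.
Its weakest steps would be:
- the aldol condensation with oxa-Michael closure: the doubly ortho-flanked ketone A1 would react slowly with aldehyde A2, which would be present as its phenoxide, and A3 and A4 would equilibrate;
- the oxygenation of ring B coupled to dehydrogenation of A4: it would need a phenol-to-quinone oxidation and an internal redox transfer without close precedent, in competition with β-elimination that opens ring C.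

The new route disconnects ring A at its two ring-fusion atoms: C4a–C4 and C8a–O1 are made together by inserting 3,4,5,6-tetramethoxybenzyne into the C(O)–O bond of an arylpropiolic acid that already carries ring B with both hydroquinone oxygens. Because C5–C8 of ring A all bear methoxy groups, the aryne is mirror-symmetric and no regiochemistry arises; the phenoxide so released then closes ring C on the alkyne (O1–C2) in the same flask. Ring A is thus never acylated or condensed as a hindered ketone, C2=C3 is born at the flavone oxidation level, and the C2′ oxygen is present from the start; the peri 5-OMe is singled out at the end by chelation.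

Key step: step 7

Assumption: 1,2,3,4-tetramethoxybenzene, methoxyhydroquinone and propiolic acid are taken as catalogue compounds; the target has no stereocentre, so no step has to set configuration.

Step 1
Reactants: 1 1,2,3,4-tetramethoxybenzene
Product: 2 1,2-dibromo-3,4,5,6-tetramethoxybenzene
Conditions: NBS (2.1 equiv), MeCN, 0 °C to rt
Reagents that add atoms: N-bromosuccinimide, O=C1CCC(=O)N1Br
Why: Electrophilic aromatic bromination; the only two free positions are each ortho and para to methoxy groups, so exhaustive bromination can give only the symmetric 1,2-dibromide.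

Step 2
Reactants: 2 1,2-dibromo-3,4,5,6-tetramethoxybenzene
Product: 4 2-bromo-3,4,5,6-tetramethoxyphenol, via lithium aryltriisopropoxyborate 3 (not isolated)
Conditions: B(OiPr)3 (1.2 equiv), then n-BuLi (1.0 equiv), THF/toluene, −78 °C; then AcOH, 30% aq. H2O2, 0 °C to rt; Na2S2O3 quench
Reagents that add atoms: hydrogen peroxide, OO
Why: Bromine–lithium exchange with in-situ borate quench, then boronate oxidation (1,2-shift of the aryl group from boron to oxygen); the two bromines are equivalent, one equivalent of n-BuLi should exchange only one, and trapping by the borate already present should outrun loss of LiBr from the ortho-bromoaryl anion.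

Step 3
Reactants: 4 2-bromo-3,4,5,6-tetramethoxyphenol
Product: 7 2,3,4,5-tetramethoxy-6-(trimethylsilyl)phenyl trifluoromethanesulfonate, via aryl trimethylsilyl ether 5 (not isolated), via lithium silylphenolate 6 (not isolated)
Conditions: HMDS (1.2 equiv), THF, 65 °C, then evaporate; n-BuLi (1.1 equiv), THF, −100 to −78 °C; Tf2O (1.2 equiv), −100 °C to rt
Reagents that add atoms: hexamethyldisilazane, C[Si](C)(C)N[Si](C)(C)C; trifluoromethanesulfonic anhydride, O=S(=O)(OS(=O)(=O)C(F)(F)F)C(F)(F)F
Why: O-silylation, then bromine–lithium exchange that triggers a 1,3 O-to-C silyl shift (retro-Brook rearrangement) to phenolate 6, which is O-triflated; this is the standard one-flask conversion of an ortho-bromophenol into an ortho-silylaryl triflate aryne precursor.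

Step 4
Reactants: 8 2-methoxybenzene-1,4-diol (methoxyhydroquinone)
Product: 9 1,4-bis(benzyloxy)-2-methoxybenzene
Conditions: BnBr (2.4 equiv), K2CO3 (3 equiv), DMF, N2, rt
Reagents that add atoms: benzyl bromide, BrCc1ccccc1
Why: Williamson ether synthesis on both phenols; benzyl ethers should survive fluoride at 125 °C and are cleaved by the same Lewis acid that later cleaves the 5-OMe.

Step 5
Reactants: 9 1,4-bis(benzyloxy)-2-methoxybenzene
Product: 10 1,4-bis(benzyloxy)-2-iodo-5-methoxybenzene
Conditions: NIS (1.05 equiv), CF3CO2H (10 mol%), MeCN, 0 °C to rt, dark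
Reagents that add atoms: N-iodosuccinimide, O=C1CCC(=O)N1I
Why: Electrophilic aromatic iodination; C5 is para to the methoxy group, ortho to a benzyloxy group and unhindered, whereas C3 lies between two alkoxy groups and C6 is activated by one oxygen only, as in the 5-halogenation of 1,2,4-trialkoxybenzenes.

Step 6
Reactants: 10 1,4-bis(benzyloxy)-2-iodo-5-methoxybenzene; 11 prop-2-ynoic acid (propiolic acid, 1.5 equiv)
Product: 12 3-[2,5-bis(benzyloxy)-4-methoxyphenyl]prop-2-ynoic acid
Conditions: Pd(PPh3)4 (5 mol%), DBU (2.4 equiv), DMSO, 35 °C; then 1 M HCl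
Reagents that add atoms: none
Why: Copper-free Sonogashira coupling of an aryl iodide with propiolic acid as its DBU carboxylate; near room temperature the carboxyl group should be retained, since decarboxylative second arylation needs much higher temperature.

Step 7
Reactants: 7 2,3,4,5-tetramethoxy-6-(trimethylsilyl)phenyl trifluoromethanesulfonate (1.5 equiv); 12 3-[2,5-bis(benzyloxy)-4-methoxyphenyl]prop-2-ynoic acid
Product: 15 2-[2,5-bis(benzyloxy)-4-methoxyphenyl]-5,6,7,8-tetramethoxy-4H-chromen-4-one, via tetramethoxybenzyne 13 (not isolated), via hydroxyaryl ynone 14 (not isolated)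
Conditions: CsF (4 equiv), THF, 125 °C, sealed tube, 24 h
Reagents that add atoms: none
Why: Fluoride removes the silyl group of 7 and triflate leaves to give aryne 13, whose two triple-bond carbons are each flanked by a methoxy group and are equivalent by the mirror plane of the ring, so the oxygen and the acyl carbon can arrive in only one relative arrangement. The cesium carboxylate of 12 adds through oxygen, the aryl anion so formed (stabilised inductively by the neighbouring methoxy group) attacks the ester carbonyl beside it, and the four-membered hemiketal alkoxide opens to the phenoxide of ynone 14, a net insertion of the aryne into the C(O)–O bond that forms C8a–O1 and C4a–C4 in one operation. This is the known C–O insertion of arynes into carboxylic acids (O-arylation followed by an anionic Fries-type 1,3-acyl shift), which with 3-arylpropiolic acids runs on to flavones. Ring C then closes by 6-endo-dig oxa-Michael addition of the phenoxide to the ynone β-carbon (O1–C2), the allenolate being protonated at C3 by bifluoride; the 5-exo-dig mode would place the charge on a carbon not conjugated to the carbonyl and is not expected in an aprotic medium without a carbophilic metal. No stereocentre is formed. The step needs the acyl shift to outrun protonation of the aryl anion, which the high temperature, the excess of 7 and the absence of any proton source stronger than bifluoride should favour.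

Step 8
Reactants: 15 2-[2,5-bis(benzyloxy)-4-methoxyphenyl]-5,6,7,8-tetramethoxy-4H-chromen-4-one
Product: 16 2-(2,5-dihydroxy-4-methoxyphenyl)-5-hydroxy-6,7,8-trimethoxy-4H-chromen-4-one
Conditions: BCl3 (6 equiv), C6HMe5 (6 equiv), CH2Cl2, −78 °C, then 0 °C; then degassed H2O, 1 M HCl
Reagents that add atoms: none
Why: Lewis acid ether cleavage: BCl3 ionises the two benzyl ethers at low temperature while pentamethylbenzene traps the benzyl cations (Friedel–Crafts alkylation), and on warming the boron chelated between the C4 carbonyl and the peri 5-OMe delivers chloride to that methyl group only, as in the selective 5-O-demethylation of polymethoxyflavones; the four other methyl ethers lack such a chelate and should survive, and aqueous acid hydrolyses the aryloxyboranes.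

## Compound list

1 | 1,2,3,4-tetramethoxybenzene | COc1ccc(OC)c(OC)c1OC | starting material
2 | 1,2-dibromo-3,4,5,6-tetramethoxybenzene | COc1c(Br)c(Br)c(OC)c(OC)c1OC | intermediate
3 | lithium (2-bromo-3,4,5,6-tetramethoxyphenyl)tri(propan-2-yloxy)borate | [Li+].CC(C)O[B-](OC(C)C)(OC(C)C)c1c(Br)c(OC)c(OC)c(OC)c1OC | intermediate (not isolated)
4 | 2-bromo-3,4,5,6-tetramethoxyphenol | COc1c(O)c(Br)c(OC)c(OC)c1OC | intermediate
5 | (2-bromo-3,4,5,6-tetramethoxyphenoxy)trimethylsilane | COc1c(O[Si](C)(C)C)c(Br)c(OC)c(OC)c1OC | intermediate (not isolated)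
6 | lithium 2,3,4,5-tetramethoxy-6-(trimethylsilyl)phenolate | [Li+].[O-]c1c([Si](C)(C)C)c(OC)c(OC)c(OC)c1OC | intermediate (not isolated)
7 | 2,3,4,5-tetramethoxy-6-(trimethylsilyl)phenyl trifluoromethanesulfonate | COc1c(OC)c(OC)c([Si](C)(C)C)c(OS(=O)(=O)C(F)(F)F)c1OC | intermediate
8 | 2-methoxybenzene-1,4-diol (methoxyhydroquinone) | COc1cc(O)ccc1O | starting material
9 | 1,4-bis(benzyloxy)-2-methoxybenzene | COc1cc(OCc2ccccc2)ccc1OCc1ccccc1 | intermediate
10 | 1,4-bis(benzyloxy)-2-iodo-5-methoxybenzene | COc1cc(OCc2ccccc2)c(I)cc1OCc1ccccc1 | intermediate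
11 | prop-2-ynoic acid (propiolic acid) | C#CC(=O)O | starting material
12 | 3-[2,5-bis(benzyloxy)-4-methoxyphenyl]prop-2-ynoic acid | COc1cc(OCc2ccccc2)c(C#CC(=O)O)cc1OCc1ccccc1 | intermediate
13 | 3,4,5,6-tetramethoxybenzyne (1,2-didehydro-3,4,5,6-tetramethoxybenzene) | COC1=C(OC)C(OC)=C(OC)C#C1 | intermediate (not isolated)
14 | 3-[2,5-bis(benzyloxy)-4-methoxyphenyl]-1-(2-hydroxy-3,4,5,6-tetramethoxyphenyl)prop-2-yn-1-one | COc1cc(OCc2ccccc2)c(C#CC(=O)c2c(O)c(OC)c(OC)c(OC)c2OC)cc1OCc1ccccc1 | intermediate (not isolated)
15 | 2-[2,5-bis(benzyloxy)-4-methoxyphenyl]-5,6,7,8-tetramethoxy-4H-chromen-4-one | COc1cc(OCc2ccccc2)c(-c2cc(=O)c3c(OC)c(OC)c(OC)c(OC)c3o2)cc1OCc1ccccc1 | intermediate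
16 | 2-(2,5-dihydroxy-4-methoxyphenyl)-5-hydroxy-6,7,8-trimethoxy-4H-chromen-4-one (achiral) | COc1cc(O)c(-c2cc(=O)c3c(O)c(OC)c(OC)c(OC)c3o2)cc1O | target

Total step count: 8. Longest linear sequence: 5 (steps 1, 2, 3, 7, 8 or steps 4, 5, 6, 7, 8).

Steps most likely to fail:

Step 7. The aryl anion may be protonated before the acyl shift, leaving only O-arylation. It may also add to the alkyne terminus instead of the carbonyl, the acid may lose CO2 at 125 °C, or the ring may close in the 5-exo mode. The fallback sets out from 4 and 12 and comes back at 14. Compound 4 would be protected as 1-bromo-2,3,4,5-tetramethoxy-6-(methoxymethoxy)benzene F1 (MOMCl, i-Pr2NEt, CH2Cl2), and 12 would be converted into 3-[2,5-bis(benzyloxy)-4-methoxyphenyl]-N-methoxy-N-methylprop-2-ynamide F2 (MeNHOMe·HCl, EDC, i-Pr2NEt). Bromine–lithium exchange on F1 (n-BuLi, THF, −78 °C) and acylation of the aryllithium by F2 would give 3-[2,5-bis(benzyloxy)-4-methoxyphenyl]-1-[2,3,4,5-tetramethoxy-6-(methoxymethoxy)phenyl]prop-2-yn-1-one F3. HCl in MeOH would cleave the acetal to 14, and K2CO3 in acetone would close 14 to 15.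

Step 2. The ortho-bromoaryl anion may lose LiBr to an aryne before it is trapped, or a second exchange may take place. The fallback sets out from 1 and comes back at 4. Rieche formylation of 1 (Cl2CHOMe, TiCl4, CH2Cl2, 0 °C) would give 2,3,4,5-tetramethoxybenzaldehyde F4. Baeyer–Villiger oxidation (mCPBA, CH2Cl2) would give 2,3,4,5-tetramethoxyphenyl formate F5, and methanolysis (K2CO3, MeOH) would give 2,3,4,5-tetramethoxyphenol F6. NBS (1 equiv, MeCN) would then brominate the single free position of F6 to give 4.

Step 8. Benzyl cations may re-attack the electron-rich rings, cleavage may run on from the 5-OMe to the 6-OMe, or the hydroquinone may oxidise during work-up. The fallback sets out from 15 and comes back at 16. MgI2·OEt2 in toluene at 80 °C acts only on an ether oxygen that can chelate magnesium together with the C4 carbonyl, and would give 2-[2,5-bis(benzyloxy)-4-methoxyphenyl]-5-hydroxy-6,7,8-trimethoxy-4H-chromen-4-one F7. Hydrogenolysis (H2, Pd/C, EtOAc) would then remove the benzyl groups under neutral conditions to give 16.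

Further compounds

F1 | step 7 | 1-bromo-2,3,4,5-tetramethoxy-6-(methoxymethoxy)benzene | COCOc1c(Br)c(OC)c(OC)c(OC)c1OC
F2 | step 7 | 3-[2,5-bis(benzyloxy)-4-methoxyphenyl]-N-methoxy-N-methylprop-2-ynamide | COc1cc(OCc2ccccc2)c(C#CC(=O)N(C)OC)cc1OCc1ccccc1
F3 | step 7 | 3-[2,5-bis(benzyloxy)-4-methoxyphenyl]-1-[2,3,4,5-tetramethoxy-6-(methoxymethoxy)phenyl]prop-2-yn-1-one | COCOc1c(C(=O)C#Cc2cc(OCc3ccccc3)c(OC)cc2OCc2ccccc2)c(OC)c(OC)c(OC)c1OC
F4 | step 2 | 2,3,4,5-tetramethoxybenzaldehyde | COc1cc(C=O)c(OC)c(OC)c1OC
F5 | step 2 | 2,3,4,5-tetramethoxyphenyl formate | COc1cc(OC=O)c(OC)c(OC)c1OC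
F6 | step 2 | 2,3,4,5-tetramethoxyphenol | COc1cc(O)c(OC)c(OC)c1OC
F7 | step 8 | 2-[2,5-bis(benzyloxy)-4-methoxyphenyl]-5-hydroxy-6,7,8-trimethoxy-4H-chromen-4-one | COc1cc(OCc2ccccc2)c(-c2cc(=O)c3c(O)c(OC)c(OC)c(OC)c3o2)cc1OCc1ccccc1
A1 | direct plan | 1-(2-hydroxy-3,4,5,6-tetramethoxyphenyl)ethan-1-one | CC(=O)c1c(O)c(OC)c(OC)c(OC)c1OC
A2 | direct plan | 3-hydroxy-4-methoxybenzaldehyde (isovanillin) | COc1ccc(C=O)cc1O
A3 | direct plan | (E)-1-(2-hydroxy-3,4,5,6-tetramethoxyphenyl)-3-(3-hydroxy-4-methoxyphenyl)prop-2-en-1-one | COc1ccc(/C=C/C(=O)c2c(O)c(OC)c(OC)c(OC)c2OC)cc1O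
A4 | direct plan | rac-2-(3-hydroxy-4-methoxyphenyl)-5,6,7,8-tetramethoxychroman-4-one | COc1ccc(C2CC(=O)c3c(OC)c(OC)c(OC)c(OC)c3O2)cc1O
A5 | direct plan | 2-(2,5-dihydroxy-4-methoxyphenyl)-5,6,7,8-tetramethoxy-4H-chromen-4-one | COc1cc(O)c(-c2cc(=O)c3c(OC)c(OC)c(OC)c(OC)c3o2)cc1O
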